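The south-east run is the south-west run with target added, and by 14 h it has made less: 46.2% of its charge against 51.3%. I read that gap as target lost in proportion to the target present (a first-order loss). Divided by the added target and the hours, it gives 0.00729 h⁻¹: the leak, the share of the target lost each hour. Divide the making rate by the leak times the target and time drops out: the target climbs while this ratio stands above one.

| flask | starting material | target | time |
|---|---|---|---|
| south-west | 0.0800 M |  |  |
| north | 0.0320 M |  |  |
| south-east | 0.0800 M | 0.0400 M |  |
| north-east | 0.160 M |  |  |
| north-west | 0.0800 M |  | 56 h |

- south-west run (time / h: [target] / M): 0.56: 0.00290; 0.96: 0.00529; 1.6: 0.00875; 2.8: 0.01420; 4.8: 0.02162; 8.2: 0.03152; 14: 0.04108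
- north run (time / h: [target] / M): 0.56: 0.00121; 0.96: 0.00146; 1.6: 0.00263; 2.8: 0.00398; 4.8: 0.00669; 8.2: 0.00965; 14: 0.01394
- south-east run (time / h: [target] / M): 0.56: 0.04295; 0.96: 0.04536; 1.6: 0.04806; 2.8: 0.05322; 4.8: 0.06016; 8.2: 0.06842; 14: 0.07700
- north-east run (time / h: [target] / M): 0.56: 0.00741; 0.96: 0.01212; 1.6: 0.01989; 2.8: 0.03213; 4.8: 0.04892; 8.2: 0.06943; 14: 0.08971

(scatter of a reading: 2 × 10⁻⁴ M)

- apparent order in [starting material] of the starting rate, round the charge of the south-west run (the rate where two percent of its starting material have turned into target) (one fixed amount of target, the same in the runs compared)
- target in the north-west run at 56 h, as a share of the starting material charged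

- Overall: starting material -> target.
- Constant volume, constant temperature.
- Bound and free are read together.
- An order is taken over about fifteen percent of the charge, up and down.

The forecast gives 1.3 (1.15 to 1.45) and 68% (59% to 79%), and of the flask it says “it then plateaus”. I keep its order.

Turn the yield round. To hold 68%, the north-west run, with the south-west charge, must still make 0.00495 h⁻¹ of its charge per hour. Over its last interval the south-west run makes target about as fast as the north run does at first, so I use the north run as the tail of that recipe. Its last interval gives 0.00925 h⁻¹ of the north-west charge per hour, about twice the holding rate, at roughly 25.1 h and still falling. My own reckoning adds the north run's target to the south-west share and takes off the leak, giving 57.7% at that hour. Between its first readings and its last interval, the north run's rate falls by a share of 0.0775 h⁻¹ each hour. I assume that this fall goes on, which puts the making rate at 8.42 × 10⁻⁴ h⁻¹ at 56 h, less than the holding rate. Over the remaining 30.9 h this estimate adds 10.8%, while the leak on 57.7% takes 13.0%. I commit to about 55.5% at 56 h, less than the forecast.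

The north-west run gives 56.8%, and the order comes out at 1.3.

    2 starting material ⇌ substrate dimer, settled at all times (24.40 M⁻¹)
    substrate dimer → target + starting material (0.2412 h⁻¹)
    2 starting material → homo dimer (0.5364 M⁻¹ h⁻¹)
    target → decomposed product (0.007560 h⁻¹)

The south-east run starts at 0.94 of the south-west rate, and the leak on its added target, taken from the south-west starting rate of 0.0708 h⁻¹ of the charge, leaves 0.949.

(The readings are simulated with constants of no real substance; noise was put on by code.)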